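**Retrosynthetic overview**

1. Feature (daucane numbering: C1 methyl-bearing fusion carbon, C2/C3 cyclopentane CH2, C4 isopropyl carbinol, C5 fusion CH, C6 ester carbinol, C7 CH2, C8 methyl carbinol, C9 secondary carbinol, C10 CH2): the oxygens on C6 and C9 of the seven-membered ring are 1,4 through C7–C8 and 1,5 through C5–C1–C10. The ring is therefore a cyclopentane-1,3-dione (C5–C6–C7–C8–C9) whose C5–C9 bond has taken up the alkene C1=C10, with C4–C3–C2 as the tether from C5 to C1.
2. Late stage: the phenol comes from a benzyl ether, the 8β,9α-diol from an 8α,9α-epoxide opened by water at C8, the ester from dauc-8-ene-4β,6α-diol, and the C8(Me)=C9 alkene from the C9 ketone by C8 methylenation and reductive 1,3-transposition.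
3. Key disconnection: the hydroazulene-6,9-dione arises by retro-aldol cleavage of C5–C9 in a 5-4-5 photoadduct, which comes from an intramolecular enone–alkene [2+2] (C5–C1 and C9–C10) of a dione enol carbonate with a free C4 hydroxyl.
4. The dione is closed by Claisen acylation (C5–C9) of a γ-keto acid derivative made by a Stetter reaction (C6–C7) on the aldehyde from ozonolysis of (S)-terpinen-4-ol, which supplies C1–C6 and the C4 stereocentre.
5. Ring order: cyclohexene opened; cyclopentenone (C5–C9) closed; cyclopentane (C1–C5) and cyclobutane closed together by light; cyclobutane and cyclopentanone merged into the seven-membered ring.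

Key step: step 11

Assumptions: (S)-terpinen-4-ol is taken as commercially available in high enantiomeric purity (to be checked by chiral GC, because C4 is the only source of absolute configuration). β denotes the face of the C1 methyl group and α the opposite face.

**Route**

Step 1
Reactants: 1 (S)-terpinen-4-ol
Product: 2 (S)-terpinen-4-ol triethylsilyl ether
Conditions: TESOTf, 2,6-lutidine, CH2Cl2, −78 → 0 °C
Reagents that add atoms: triethylsilyl trifluoromethanesulfonate CC[Si](CC)(CC)OS(=O)(=O)C(F)(F)F
Why: Silyl triflate with a hindered pyridine base silylates hindered tertiary alcohols, and masking O4 prevents lactol formation with the C1 ketone and retro-aldol chemistry of the β-oxygenated carbonyl compounds that follow, while C4 is not touched.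

Step 2
Reactants: 2 (S)-terpinen-4-ol triethylsilyl ether
Product: 4 (S)-6-oxo-3-(propan-2-yl)-3-(triethylsilyloxy)heptanal, via secondary ozonide 3 (not isolated)
Conditions: O3, CH2Cl2, −78 °C; then PPh3, −78 °C → rt
Reagents that add atoms: ozone [O-][O+]=O
Why: Ozonolysis (Criegee mechanism) with phosphine reduction cleaves the only alkene into the C1 methyl ketone and the C6 aldehyde without affecting the silyl ether or C4.

Step 3
Reactants: 4 (S)-6-oxo-3-(propan-2-yl)-3-(triethylsilyloxy)heptanal
Product: 5 (S)-7,7-dimethoxy-5-(propan-2-yl)-5-(triethylsilyloxy)heptan-2-one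
Conditions: HC(OMe)3, CeCl3·7H2O (cat.), MeOH, rt
Reagents that add atoms: trimethyl orthoformate COC(OC)OC
Why: Lanthanide-catalysed acetalisation is selective for aldehydes over ketones, so only C6 is masked, independently of the direction in which the primary ozonide fragmented.

Step 4
Reactants: 5 (S)-7,7-dimethoxy-5-(propan-2-yl)-5-(triethylsilyloxy)heptan-2-one
Product: 6 (S)-1,1-dimethoxy-6-methyl-3-(propan-2-yl)-3-(triethylsilyloxy)hept-6-ene
Conditions: Ph3PCH3Br, KOtBu, THF, 0 °C → rt
Reagents that add atoms: methylenetriphenylphosphorane C=P(c1ccccc1)(c1ccccc1)c1ccccc1, made in the flask from methyltriphenylphosphonium bromide C[P+](c1ccccc1)(c1ccccc1)c1ccccc1.[Br-]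
Why: Wittig methylenation of the unhindered methyl ketone installs C10, and the acetal and silyl ether are inert to the ylide.

Step 5
Reactants: 6 (S)-1,1-dimethoxy-6-methyl-3-(propan-2-yl)-3-(triethylsilyloxy)hept-6-ene
Product: 7 (S)-6-methyl-3-(propan-2-yl)-3-(triethylsilyloxy)hept-6-enal
Conditions: 10% aq. oxalic acid on SiO2, CH2Cl2, rt
Reagents that add atoms: water O
Why: Mild acetal hydrolysis on wet acidic silica frees the aldehyde while the hindered tertiary silyl ether and the 1,1-disubstituted alkene survive and β-elimination is avoided.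

Step 6
Reactants: 7 (S)-6-methyl-3-(propan-2-yl)-3-(triethylsilyloxy)hept-6-enal; 8 methyl acrylate
Product: 9 methyl (S)-9-methyl-4-oxo-6-(propan-2-yl)-6-(triethylsilyloxy)dec-9-enoate
Conditions: 3-benzyl-5-(2-hydroxyethyl)-4-methylthiazolium chloride (20 mol%), Et3N, 1,4-dioxane, 70 °C
Reagents that add atoms: none
Why: In the Stetter reaction the thiazolylidene turns the aliphatic aldehyde into a Breslow acyl-anion equivalent that adds 1,4 to the acrylate and forms C6–C7, and the quaternary C4 next to C5 slows acyloin self-condensation.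

Step 7
Reactants: 9 methyl (S)-9-methyl-4-oxo-6-(propan-2-yl)-6-(triethylsilyloxy)dec-9-enoate
Product: 10 (S)-9-methyl-4-oxo-6-(propan-2-yl)-6-(triethylsilyloxy)dec-9-enoic acid
Conditions: LiOH·H2O, THF/H2O (3:1), 0 °C; then 1 M HCl to pH 4
Reagents that add atoms: lithium hydroxide [Li+].[OH-]
Why: Cold saponification cleaves the unhindered methyl ester faster than hydroxide can enolise the hindered ketone and expel the β-silyloxy group.

Step 8
Reactants: 10 (S)-9-methyl-4-oxo-6-(propan-2-yl)-6-(triethylsilyloxy)dec-9-enoic acid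
Product: 11 pentafluorophenyl (S)-9-methyl-4-oxo-6-(propan-2-yl)-6-(triethylsilyloxy)dec-9-enoate
Conditions: C6F5OH, EDC·HCl, DMAP (cat.), CH2Cl2, 0 °C → rt
Reagents that add atoms: pentafluorophenol Oc1c(F)c(F)c(F)c(F)c1F
Why: Carbodiimide (Steglich-type) esterification gives an active ester that is electrophilic enough for C-acylation under weakly basic conditions.

Step 9
Reactants: 11 pentafluorophenyl (S)-9-methyl-4-oxo-6-(propan-2-yl)-6-(triethylsilyloxy)dec-9-enoate
Product: 13 benzyl 2-[2,6-dimethyl-3-(triethylsilyloxy)hept-6-en-3-yl]-3-oxocyclopent-1-en-1-yl carbonate (C4 as in 1), via bromomagnesium dione enolate 12 (not isolated)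
Conditions: MgBr2·OEt2, iPr2NEt, CH2Cl2 (0.01 M), rt; then ClCO2Bn, 0 °C
Reagents that add atoms: benzyl chloroformate O=C(Cl)OCc1ccccc1
Why: Proposed new method: MgBr2 activates the C6 ketone so that iPr2NEt forms the magnesium enolate reversibly at C5, which attacks the pentafluorophenyl ester at C9 [5-(enolendo)-exo-trig] and closes the ring C5–C6–C7–C8–C9; the enolate towards C7 cannot close a ring, any enol lactone from O-acylation can be reopened by pentafluorophenoxide, deprotonation of the vinylogous acid makes the C-acylation irreversible, and the congested C5 then directs benzyl chloroformate to oxygen to give the only possible enol carbonate of the symmetrical dione; the closest known reactions are the intermolecular MgBr2/amine soft-enolisation C-acylation of ketones with pentafluorophenyl esters and the alkoxide-mediated cyclisation of 4-oxoalkanoates to 2-substituted cyclopentane-1,3-diones, and the weak base is chosen because the C5 enolate carries the C4 silyloxy group in the β-position; a benzyl carbonate is used because it can later be removed from a tertiary cyclobutanol under neutral conditions.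

Step 10
Reactants: 13 benzyl 2-[2,6-dimethyl-3-(triethylsilyloxy)hept-6-en-3-yl]-3-oxocyclopent-1-en-1-yl carbonate
Product: 14 benzyl 2-(3-hydroxy-2,6-dimethylhept-6-en-3-yl)-3-oxocyclopent-1-en-1-yl carbonate (C4 as in 1)
Conditions: HF·pyridine, pyridine, THF, 0 °C → rt
Reagents that add atoms: none
Why: Buffered HF·pyridine removes the silyl group without base and with a weak nucleophile, so the enol carbonate (a vinylogous mixed anhydride) survives and the hydroxyl needed for stereocontrol is set free.

Step 11
Reactants: 14 benzyl 2-(3-hydroxy-2,6-dimethylhept-6-en-3-yl)-3-oxocyclopent-1-en-1-yl carbonate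
Product: 15 5-4-5 tricyclic photoadduct (cyclobutane C5–C1–C10–C9 cis-fused to cyclopentane C1–C5 and to cyclopentanone C5–C9; C9 benzyl carbonate; C6 ketone; C4 hydroxyl cis to C1 methyl)
Conditions: hν (350 nm, Pyrex), CH2Cl2 (5 mM), degassed, 0 °C
Reagents that add atoms: none
Why: Excitation of the β-acyloxy enone near 350 nm and intersystem crossing give the enone triplet, which adds to the tethered 1,1-disubstituted alkene through a triplet 1,4-biradical that collapses after spin inversion, so that C5–C1 and C9–C10 are both formed. The closest known reactions are the intramolecular de Mayo [2+2] photocycloadditions of enol esters of 2-(pent-4-enyl)cyclopentane-1,3-diones and the hydrogen-bond-directed intramolecular photocycloadditions of enones that carry a hydroxyl on the carbon attached to the α-position. The cyclopentane C1–C2–C3–C4–C5 closes in the 1,5 (5-exo-trig) mode through the three-atom tether and the cyclobutane C5–C1–C10–C9 closes in the straight (fused) mode by radical recombination, the crossed mode being excluded because it would need a bicyclo[3.1.1]heptane core. Of the new stereocentres C1, C5 and C9, the last two follow from the obligatory cis fusion of both five-membered rings to the cyclobutane and are erased (C9) or reset (C5) in step 12, whereas C1 is controlled by C4 through the enone face that the tether reaches. The selectivity needed is therefore facial, and it is secured by the hydrogen bond from the free C4 hydroxyl to the C6 carbonyl in a non-hydrogen-bonding solvent, which fixes the rotamer about C4–C5 with the tether over one face and the isopropyl group on the other beside the carbonate, so that the C1 methyl ends up cis to the hydroxyl. The symmetrical dione gives only one enol carbonate, and the excited-state addition tolerates the congestion of joining C5 to C1 beside the fully substituted C4.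

Step 12
Reactants: 15 5-4-5 tricyclic photoadduct
Product: 17 trans-fused 4β-hydroxy-8-demethyldaucane-6,9-dione (1β-methyl; 5α-H), via cyclobutanol 16 (not isolated)
Conditions: H2 (1 atm), 10% Pd/C, EtOAc, rt; filter; then K2CO3 (cat.), MeOH, 0 °C, short; AcOH quench
Reagents that add atoms: none
Why: Hydrogenolysis of the benzyl carbonate and loss of CO2 unmask a cyclobutanol at C9 β to the C6 ketone, whose strain drives the retro-aldol cleavage of C5–C9 (de Mayo fragmentation) to the seven-membered ring, and the brief carbonate treatment completes this and equilibrates C5 to the trans fusion, which should be favoured because C6 then lies cis to the hydroxyl and not to the isopropyl group on the cyclopentane.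

Step 13
Reactants: 17 trans-fused 4β-hydroxy-8-demethyldaucane-6,9-dione
Product: 18 4β,6α-dihydroxy-8-demethyldaucan-9-one
Conditions: Me4NBH(OAc)3, MeCN/AcOH (1:1), −30 → −20 °C
Reagents that add atoms: none
Why: In this hydroxyl-directed reduction the C4 hydroxyl exchanges onto boron and delivers hydride through a six-membered transition state to the β-hydroxy ketone C6 only (the isolated C9 ketone is inert to the reagent), from the face of O4, which should give the 6α-alcohol with H6 anti to H5.

Step 14
Reactants: 18 4β,6α-dihydroxy-8-demethyldaucan-9-one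
Product: 19 6α-(tert-butyldimethylsilyloxy)-4β-hydroxy-8-demethyldaucan-9-one
Conditions: TBSOTf (1.1 equiv), 2,6-lutidine, CH2Cl2, −78 °C
Reagents that add atoms: tert-butyldimethylsilyl trifluoromethanesulfonate CC(C)(C)[Si](C)(C)OS(=O)(=O)C(F)(F)F
Why: At −78 °C the silyl triflate reacts with the secondary C6 hydroxyl much faster than with the congested tertiary C4 hydroxyl, which blocks C6–OH for the enolate and Mitsunobu steps and excludes transannular hemiketal formation with C9.

Step 15
Reactants: 19 6α-(tert-butyldimethylsilyloxy)-4β-hydroxy-8-demethyldaucan-9-one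
Product: 22 6α-(tert-butyldimethylsilyloxy)-4β-hydroxy-8-methylidene-8-demethyldaucan-9-one, via Mannich base 20 (not isolated), via trimethylammonium iodide 21 (not isolated)
Conditions: LDA (2.2 equiv), THF, −78 °C; CH2=NMe2+ I−, −78 °C → rt; then MeI, CH2Cl2, rt; then DBU, 0 °C
Reagents that add atoms: N,N-dimethylmethyleneiminium iodide (Eschenmoser's salt) C=[N+](C)C.[I-]
Why: Kinetic deprotonation of the C9 ketone should occur at C8 and not at the neopentyl C10 next to quaternary C1, the Mannich reaction with Eschenmoser's salt fixes the new carbon at C8, and quaternisation followed by base-induced β-elimination of trimethylamine gives the α-methylene ketone.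

Step 16
Reactants: 22 6α-(tert-butyldimethylsilyloxy)-4β-hydroxy-8-methylidene-8-demethyldaucan-9-one
Product: 23 6α-(tert-butyldimethylsilyloxy)-8-methylidene-8-demethyldaucane-4β,9-diol (C9 epimers)
Conditions: NaBH4, CeCl3·7H2O, MeOH, −78 → −40 °C
Reagents that add atoms: none
Why: Luche conditions give clean 1,2-reduction of the exocyclic enone, and the C9 configuration is immaterial because C9 becomes sp2 in the next step.

Step 17
Reactants: 23 6α-(tert-butyldimethylsilyloxy)-8-methylidene-8-demethyldaucane-4β,9-diol
Product: 26 6α-(tert-butyldimethylsilyloxy)dauc-8-en-4β-ol, via sulfonylhydrazine adduct 24 (not isolated), via allylic diazene 25 (not isolated)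
Conditions: 2-nitrobenzenesulfonylhydrazide, PPh3, DEAD, THF, −30 °C; then rt
Reagents that add atoms: none
Why: Mitsunobu displacement of the allylic C9 hydroxyl by the sulfonylhydrazide, loss of the sulfinic acid on warming and retro-ene loss of N2 from the allylic diazene transfer hydrogen to the exocyclic CH2 and move the alkene to C8=C9 (reductive 1,3-transposition of an allylic alcohol), which fixes the trisubstituted alkene regiospecifically while the tertiary C4 hydroxyl is inert.

Step 18
Reactants: 26 6α-(tert-butyldimethylsilyloxy)dauc-8-en-4β-ol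
Product: 27 dauc-8-ene-4β,6α-diol
Conditions: TBAF, THF, 0 °C → rt; aq. NH4Cl
Reagents that add atoms: none
Why: Fluoride cleaves the secondary silyl ether without affecting the trisubstituted alkene or the tertiary alcohol.

Step 19
Reactants: 27 dauc-8-ene-4β,6α-diol; 28 4-(benzyloxy)benzoic acid
Product: 29 dauc-8-ene-4β,6α-diol 6-O-[4-(benzyloxy)benzoate] (ferutinin benzyl ether)
Conditions: DCC, DMAP, CH2Cl2, rt
Reagents that add atoms: none
Why: Steglich esterification acylates the secondary C6 hydroxyl, while the tertiary C4 hydroxyl flanked by isopropyl is too hindered to react.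

Step 20
Reactants: 29 dauc-8-ene-4β,6α-diol 6-O-[4-(benzyloxy)benzoate]
Product: 30 8α,9α-epoxide of 29
Conditions: mCPBA, NaHCO3, CH2Cl2, 0 °C
Reagents that add atoms: 3-chloroperoxybenzoic acid O=C(OO)c1cccc(Cl)c1
Why: Prilezhaev epoxidation of the trisubstituted alkene should occur on the α face, opposite the pseudo-axial β-methyl on C1 that is 1,3 to C9, while the 6α-ester is pseudo-equatorial and shields little.

Step 21
Reactants: 30 8α,9α-epoxide of 29
Product: 31 benzyl ether of the target
Conditions: HClO4 (cat.), THF/H2O (1:3), 0 °C → rt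
Reagents that add atoms: water O
Why: Acid-catalysed epoxide hydrolysis is a borderline SN2 opening at the tertiary C8 with inversion, which should give the trans 8β,9α-diol, and the water-rich medium favours water over transannular attack by the C4 hydroxyl.

Step 22
Reactants: 31 benzyl ether of the target
Product: 32 target CNP0197754.1
Conditions: H2 (1 atm), 10% Pd/C, EtOAc, rt
Reagents that add atoms: none
Why: Hydrogenolysis removes the benzyl aryl ether, and no alkene remains while the ester and the alcohols are inert.

**Compound list**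

1 | (S)-terpinen-4-ol | CC(C)[C@]1(O)CCC(C)=CC1 | starting material
2 | (S)-terpinen-4-ol triethylsilyl ether | CC(C)[C@]1(O[Si](CC)(CC)CC)CCC(C)=CC1 | intermediate
3 | secondary ozonide of 2 (1,2,4-trioxolane across C1 and C6; mixture at the new acetal carbons) | CC12CC[C@](C(C)C)(O[Si](CC)(CC)CC)CC(OO1)O2 | intermediate (not isolated)
4 | (S)-6-oxo-3-(propan-2-yl)-3-(triethylsilyloxy)heptanal | CC(C)[C@](O[Si](CC)(CC)CC)(CCC(C)=O)CC=O | intermediate
5 | (S)-7,7-dimethoxy-5-(propan-2-yl)-5-(triethylsilyloxy)heptan-2-one | CC(C)[C@](O[Si](CC)(CC)CC)(CCC(C)=O)CC(OC)OC | intermediate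
6 | (S)-1,1-dimethoxy-6-methyl-3-(propan-2-yl)-3-(triethylsilyloxy)hept-6-ene | CC(C)[C@](O[Si](CC)(CC)CC)(CCC(C)=C)CC(OC)OC | intermediate
7 | (S)-6-methyl-3-(propan-2-yl)-3-(triethylsilyloxy)hept-6-enal | CC(C)[C@](O[Si](CC)(CC)CC)(CCC(C)=C)CC=O | intermediate
8 | methyl acrylate | C=CC(=O)OC | starting material
9 | methyl (S)-9-methyl-4-oxo-6-(propan-2-yl)-6-(triethylsilyloxy)dec-9-enoate | CC(C)[C@](O[Si](CC)(CC)CC)(CCC(C)=C)CC(=O)CCC(=O)OC | intermediate
10 | (S)-9-methyl-4-oxo-6-(propan-2-yl)-6-(triethylsilyloxy)dec-9-enoic acid | CC(C)[C@](O[Si](CC)(CC)CC)(CCC(C)=C)CC(=O)CCC(=O)O | intermediate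
11 | pentafluorophenyl ester of 10 | CC(C)[C@](O[Si](CC)(CC)CC)(CCC(C)=C)CC(=O)CCC(=O)Oc1c(F)c(F)c(F)c(F)c1F | intermediate
12 | bromomagnesium enolate of 2-[2,6-dimethyl-3-(triethylsilyloxy)hept-6-en-3-yl]cyclopentane-1,3-dione | CC(C)[C@](O[Si](CC)(CC)CC)(CCC(C)=C)C1=C(O[Mg]Br)CCC1=O | intermediate (not isolated)
13 | benzyl 2-[2,6-dimethyl-3-(triethylsilyloxy)hept-6-en-3-yl]-3-oxocyclopent-1-en-1-yl carbonate (C4 as in 1) | CC(C)[C@](O[Si](CC)(CC)CC)(CCC(C)=C)C1=C(OC(=O)OCc2ccccc2)CCC1=O | intermediate
14 | benzyl 2-(3-hydroxy-2,6-dimethylhept-6-en-3-yl)-3-oxocyclopent-1-en-1-yl carbonate (photosubstrate) | CC(C)[C@](O)(CCC(C)=C)C1=C(OC(=O)OCc2ccccc2)CCC1=O | intermediate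
15 | 5-4-5 tricyclic photoadduct (all-cis ring fusions; C4 hydroxyl cis to C1 methyl; C9 benzyl carbonate; C6 ketone) | CC(C)[C@]1(O)CC[C@]2(C)C[C@@]3(OC(=O)OCc4ccccc4)CCC(=O)[C@@]123 | intermediate
16 | C9 cyclobutanol corresponding to 15 | CC(C)[C@]1(O)CC[C@]2(C)C[C@@]3(O)CCC(=O)[C@@]123 | intermediate (not isolated)
17 | trans-fused 4β-hydroxy-8-demethyldaucane-6,9-dione (1β-Me, 5α-H) | CC(C)[C@]1(O)CC[C@]2(C)CC(=O)CCC(=O)[C@H]21 | intermediate
18 | 4β,6α-dihydroxy-8-demethyldaucan-9-one | CC(C)[C@]1(O)CC[C@]2(C)CC(=O)CC[C@H](O)[C@H]21 | intermediate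
19 | 6α-(tert-butyldimethylsilyloxy)-4β-hydroxy-8-demethyldaucan-9-one | CC(C)[C@]1(O)CC[C@]2(C)CC(=O)CC[C@H](O[Si](C)(C)C(C)(C)C)[C@H]21 | intermediate
20 | 8-(dimethylaminomethyl) derivative of 19 (C8 epimers) | CC(C)[C@]1(O)CC[C@]2(C)CC(=O)C(CN(C)C)C[C@H](O[Si](C)(C)C(C)(C)C)[C@H]21 | intermediate (not isolated)
21 | trimethylammonium iodide from 20 (C8 epimers) | CC(C)[C@]1(O)CC[C@]2(C)CC(=O)C(C[N+](C)(C)C)C[C@H](O[Si](C)(C)C(C)(C)C)[C@H]21.[I-] | intermediate (not isolated)
22 | 6α-(tert-butyldimethylsilyloxy)-4β-hydroxy-8-methylidene-8-demethyldaucan-9-one | CC(C)[C@]1(O)CC[C@]2(C)CC(=O)C(=C)C[C@H](O[Si](C)(C)C(C)(C)C)[C@H]21 | intermediate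
23 | 6α-(tert-butyldimethylsilyloxy)-8-methylidene-8-demethyldaucane-4β,9-diol (C9 epimers) | CC(C)[C@]1(O)CC[C@]2(C)CC(O)C(=C)C[C@H](O[Si](C)(C)C(C)(C)C)[C@H]21 | intermediate
24 | N-(C9-allyl)-N-(2-nitrobenzenesulfonyl)hydrazine from 23 | CC(C)[C@]1(O)CC[C@]2(C)CC(N(N)S(=O)(=O)c3ccccc3[N+](=O)[O-])C(=C)C[C@H](O[Si](C)(C)C(C)(C)C)[C@H]21 | intermediate (not isolated)
25 | C9 allylic diazene | CC(C)[C@]1(O)CC[C@]2(C)CC(N=N)C(=C)C[C@H](O[Si](C)(C)C(C)(C)C)[C@H]21 | intermediate (not isolated)
26 | dauc-8-ene-4β,6α-diol 6-O-TBS ether | CC(C)[C@]1(O)CC[C@]2(C)CC=C(C)C[C@H](O[Si](C)(C)C(C)(C)C)[C@H]21 | intermediate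
27 | dauc-8-ene-4β,6α-diol | CC(C)[C@]1(O)CC[C@]2(C)CC=C(C)C[C@H](O)[C@H]21 | intermediate
28 | 4-(benzyloxy)benzoic acid | OC(=O)c1ccc(OCc2ccccc2)cc1 | starting material
29 | dauc-8-ene-4β,6α-diol 6-O-[4-(benzyloxy)benzoate] (ferutinin benzyl ether) | CC(C)[C@]1(O)CC[C@]2(C)CC=C(C)C[C@H](OC(=O)c3ccc(OCc4ccccc4)cc3)[C@H]21 | intermediate
30 | 8α,9α-epoxide of 29 | CC(C)[C@]1(O)CC[C@]2(C)C[C@@H]3O[C@]3(C)C[C@H](OC(=O)c4ccc(OCc5ccccc5)cc4)[C@H]21 | intermediate
31 | 4β,8β,9α-trihydroxydaucan-6α-yl 4-(benzyloxy)benzoate | CC(C)[C@]1(O)CC[C@]2(C)C[C@H](O)[C@@](C)(O)C[C@H](OC(=O)c3ccc(OCc4ccccc4)cc3)[C@H]21 | intermediate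
32 | CNP0197754.1, 4β,8β,9α-trihydroxydaucan-6α-yl 4-hydroxybenzoate | CC(C)[C@]1(O)CC[C@]2(C)C[C@H](O)[C@@](C)(O)C[C@H](OC(=O)c3ccc(O)cc3)[C@H]21 | target

**Step count and risks**

Total step count: 22. Longest linear sequence: 22 steps (1 to 32).

Steps most likely to fail:

Step 9. The ring closure may not take place. C-acylation at the neopentyl C5 through a 5-(enolendo) geometry is slow, so O-acylation to enol lactones, intermolecular condensation or β-elimination of triethylsilanol from the C5 enolate may take over. The fallback uses known chemistry and sets out from keto ester 9. The classical alkoxide-mediated cyclisation of a 4-oxoalkanoate (KOtBu, THF, 0 °C, short contact) would give the potassium enolate of 2-[2,6-dimethyl-3-(triethylsilyloxy)hept-6-en-3-yl]cyclopentane-1,3-dione F1. This is acylated in the same flask with benzyl chloroformate and comes back to the route at 13. Steps 7 and 8 are then not needed, at the price of a stronger base next to the β-silyloxy ketone.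

Step 21. Transannular participation may compete with hydrolysis. The 4β-hydroxyl can reach the β face of C8 and open the protonated epoxide faster than water, giving a 4,8-oxide, which is the kind of ether formation daucane 8,9-epoxides with a nearby hydroxyl are known for. The fallback sets out from 29. The C4 hydroxyl is silylated (TESOTf, 2,6-lutidine) to the C4 triethylsilyl ether of 29 F2. Epoxidation as in step 20 gives the silylated 8α,9α-epoxide F3, hydrolysis as in step 21 gives the silylated 8β,9α-diol F4, and HF·pyridine removes the silyl group to come back at 31.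

Step 6. The aldehyde may be consumed by acyloin self-condensation, or may lose triethylsilanol by base-induced β-elimination at 70 °C, before the Breslow intermediate adds to the acrylate. The fallback sets out from aldehyde 7 and replaces the umpolung by an acyl electrophile. Pinnick oxidation (NaClO2, NaH2PO4, 2-methyl-2-butene) gives (S)-6-methyl-3-(propan-2-yl)-3-(triethylsilyloxy)hept-6-enoic acid F5. Thioesterification (EtSH, DCC, DMAP) gives the S-ethyl thioester F6. Fukuyama coupling with (3-methoxy-3-oxopropyl)zinc iodide F7 (from methyl 3-iodopropanoate and zinc; PdCl2(PPh3)2, toluene, rt) gives keto ester 9, where the route is rejoined.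

**Further compounds**

F1 | step 9 | potassium enolate of 2-[2,6-dimethyl-3-(triethylsilyloxy)hept-6-en-3-yl]cyclopentane-1,3-dione | CC(C)[C@](O[Si](CC)(CC)CC)(CCC(C)=C)C1=C([O-])CCC1=O.[K+]
F2 | step 21 | C4 triethylsilyl ether of 29 | CC(C)[C@]1(O[Si](CC)(CC)CC)CC[C@]2(C)CC=C(C)C[C@H](OC(=O)c3ccc(OCc4ccccc4)cc3)[C@H]21
F3 | step 21 | C4 triethylsilyl ether of the 8α,9α-epoxide 30 | CC(C)[C@]1(O[Si](CC)(CC)CC)CC[C@]2(C)C[C@@H]3O[C@]3(C)C[C@H](OC(=O)c4ccc(OCc5ccccc5)cc4)[C@H]21
F4 | step 21 | C4 triethylsilyl ether of the 8β,9α-diol 31 | CC(C)[C@]1(O[Si](CC)(CC)CC)CC[C@]2(C)C[C@H](O)[C@@](C)(O)C[C@H](OC(=O)c3ccc(OCc4ccccc4)cc3)[C@H]21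
F5 | step 6 | (S)-6-methyl-3-(propan-2-yl)-3-(triethylsilyloxy)hept-6-enoic acid | CC(C)[C@](O[Si](CC)(CC)CC)(CCC(C)=C)CC(=O)O
F6 | step 6 | S-ethyl (S)-6-methyl-3-(propan-2-yl)-3-(triethylsilyloxy)hept-6-enethioate | CC(C)[C@](O[Si](CC)(CC)CC)(CCC(C)=C)CC(=O)SCC
F7 | step 6 | (3-methoxy-3-oxopropyl)zinc iodide | COC(=O)CC[Zn]I
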